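The cyclohexene is cut at C2–C3 and C5–C6 (ring numbered from C1, the carbon bearing the side chain; C2 carries the methyl, C6 the gem-dimethyl group). C2 and C6 flank C1, so they are the α and α′ carbons of a latent C1 ketone, and C3–C4–C5 is a bare trimethylene unit. The key step is a one-pot α,α′-annulation: acyclic 2-methylpentan-3-one and 1-chloro-3-iodopropane give the ring, both bonds and the quaternary carbon. The ketone becomes an enol triflate that is coupled late with a 1,2-dioxane chain built from (S)-2-methylglycidol by perhydrolysis and SN2 ring closure (both invertive). A catalyst-controlled epoxidation ends the route.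

Key step: step 1

Remark: but-1-en-3-yne (19) is taken as its commercial solution and the enantiomer of the D-fructose-derived Shi ketone as available; one-pot sequences count as one step.
Remark: the carboxylic acid is carried unprotected from step 10 on; where an ylide or 9-BBN is used, one extra equivalent is consumed by it.

Step 1
Reactants: 1 2-methylpentan-3-one; 2 1-chloro-3-iodopropane
Product: 4 racemic 2,2,6-trimethylcyclohexan-1-one, via 6-chloro-2,4-dimethylhexan-3-one 3 (not isolated)
Conditions: LiN(iPr)2, THF, −78 °C; then 2, DMPU, −78 → 0 °C; then KOtBu, NaI (cat.), t-BuOH, 50 °C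
Reagents that add atoms: none
Why: LiN(iPr)2 removes the less hindered methylene proton of 1 under kinetic control and the enolate is alkylated by the iodide end of 2, which forms the C2–C3 bond; KOtBu in t-BuOH then equilibrates the enolates of 3, and the enolate on the isopropyl side displaces the chloride (activated by NaI), which forms the C5–C6 bond. The closest known reaction type is the α,α′-annulation of a ketone with a 1,3-dihalide, a double enolate alkylation. The ring closes by a 6-(enolendo)-exo-tet C-alkylation, which the Baldwin rules allow and which also creates the quaternary carbon C6. The only stereocenter formed (C2) is not controlled and need not be, because step 2 makes it trigonal. The step needs regiocontrol in the first alkylation (secured by kinetic enolisation at the CH2 group), iodide-over-chloride chemoselectivity, and C- over O-alkylation in the closure (favoured by a potassium enolate in a protic medium; C-alkylation from the other enolate would need a cyclobutane).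

Step 2
Reactants: 4 racemic 2,2,6-trimethylcyclohexan-1-one
Product: 5 2,6,6-trimethylcyclohex-1-en-1-yl trifluoromethanesulfonate
Conditions: LiN(iPr)2, THF, −78 → 0 °C; PhNTf2, 0 °C → rt
Reagents that add atoms: N-phenylbis(trifluoromethanesulfonimide), O=S(=O)(N(c1ccccc1)S(=O)(=O)C(F)(F)F)C(F)(F)F
Why: Enol triflate formation: the ketone has a single α-hydrogen, so only the tetrasubstituted enolate can form, and PhNTf2 sulfonylates it on oxygen; the racemic stereocenter of 4 becomes trigonal.

Step 3
Reactants: 6 (S)-2-methylglycidol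
Product: 7 [(2R)-2-methyloxiran-2-yl]methyl 4-methylbenzenesulfonate
Conditions: TsCl, Et3N, DMAP (cat.), CH2Cl2, 0 °C
Reagents that add atoms: 4-methylbenzenesulfonyl chloride, Cc1ccc(cc1)S(=O)(=O)Cl
Why: Sulfonylation of the primary alcohol (tosylate formation); no bond to the stereocenter is touched, and its descriptor changes from S to R only because CH2OTs now outranks the ring CH2.

Step 4
Reactants: 7 [(2R)-2-methyloxiran-2-yl]methyl 4-methylbenzenesulfonate
Product: 9 (2R)-2-(but-3-en-1-yl)-2-methyloxirane, via (2R)-2-hydroxy-2-methylhept-6-en-1-yl 4-methylbenzenesulfonate 8 (not isolated)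
Conditions: allylMgBr, CuI (cat.), THF, −40 → 0 °C; then K2CO3, MeOH, rt
Reagents that add atoms: allylmagnesium bromide, C=CC[Mg]Br
Why: Copper-catalysed Grignard opening of the epoxide at its CH2 carbon gives a tertiary alkoxide, which then displaces the neighbouring tosylate (intramolecular Williamson etherification, 3-exo-tet); the epoxide is transposed and the quaternary stereocenter, none of whose bonds is broken, is carried over unchanged.

Step 5
Reactants: 9 (2R)-2-(but-3-en-1-yl)-2-methyloxirane
Product: 10 3-[(2R)-2-methyloxiran-2-yl]propanal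
Conditions: O3, CH2Cl2, −78 °C; then PPh3, −78 °C → rt
Reagents that add atoms: ozone, [O-][O+]=O
Why: Ozonolysis with reductive work-up cleaves the only alkene to the aldehyde; the 2,2-disubstituted epoxide is inert to ozone and to PPh3.

Step 6
Reactants: 10 3-[(2R)-2-methyloxiran-2-yl]propanal
Product: 11 (3S,4R)-3-methyl-6-[(2R)-2-methyloxiran-2-yl]hex-1-en-4-ol
Conditions: (E)-but-2-ene, KOtBu, n-BuLi, THF, −78 → −45 °C; (−)-Ipc2BOMe, −78 °C; BF3·OEt2, −78 °C; then 10, −78 °C; NaOH, H2O2, 0 °C → rt
Reagents that add atoms: (E)-but-2-ene (transferred as its diisopinocampheylborane), C/C=C/C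
Why: Brown crotylboration: the (E)-crotylborane reacts through a chair Zimmerman–Traxler transition state, so the E geometry gives the anti relation of OH and CH3, and the isopinocampheyl groups derived from (+)-α-pinene direct the transfer to the Si face of the aldehyde, which sets the (4R) carbinol and (3S) methyl centres under reagent control.

Step 7
Reactants: 11 (3S,4R)-3-methyl-6-[(2R)-2-methyloxiran-2-yl]hex-1-en-4-ol
Product: 12 (3S,4R)-3-methyl-6-[(2R)-2-methyloxiran-2-yl]hex-1-en-4-yl methanesulfonate
Conditions: MsCl, Et3N, CH2Cl2, 0 °C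
Reagents that add atoms: methanesulfonyl chloride, CS(=O)(=O)Cl
Why: Mesylation of the secondary alcohol (O–S bond formation, retention) turns the hydroxyl into the leaving group for step 9.

Step 8
Reactants: 12 (3S,4R)-3-methyl-6-[(2R)-2-methyloxiran-2-yl]hex-1-en-4-yl methanesulfonate
Product: 13 (2S,5R,6S)-2-hydroperoxy-1-hydroxy-2,6-dimethyloct-7-en-5-yl methanesulfonate
Conditions: H2O2 (anhydrous solution in Et2O), H3PMo12O40 (cat.), Et2O, rt
Reagents that add atoms: hydrogen peroxide, OO
Why: Acid-catalysed perhydrolysis of the epoxide: H2O2 attacks the tertiary carbon, which carries most of the positive charge of the activated epoxide, from the side opposite the leaving oxygen (borderline SN2), so the tertiary hydroperoxide centre should form with inversion; the terminal alkene and the mesylate are inert.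

Step 9
Reactants: 13 (2S,5R,6S)-2-hydroperoxy-1-hydroxy-2,6-dimethyloct-7-en-5-yl methanesulfonate
Product: 14 [(3S,6S)-6-[(2S)-but-3-en-2-yl]-3-methyl-1,2-dioxan-3-yl]methanol
Conditions: KOtBu, 18-crown-6, THF, 0 °C
Reagents that add atoms: none
Why: Intramolecular SN2 alkylation of the hydroperoxide anion (6-exo-tet) closes the 1,2-dioxane with inversion at the secondary carbon, which turns the anti relation of step 6 into the syn relation of the target; there is no acidic C–H next to the leaving group, so elimination should not compete, and the far less acidic primary alcohol stays protonated.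

Step 10
Reactants: 14 [(3S,6S)-6-[(2S)-but-3-en-2-yl]-3-methyl-1,2-dioxan-3-yl]methanol
Product: 16 (2R)-2-[(3S,6S)-6-(hydroxymethyl)-6-methyl-1,2-dioxan-3-yl]propanoic acid, via (2R)-2-[(3S,6S)-6-(hydroxymethyl)-6-methyl-1,2-dioxan-3-yl]propanal 15 (not isolated)
Conditions: O3, CH2Cl2–MeOH, −78 °C; Me2S, −78 °C → rt; then NaClO2, NaH2PO4, 2-methylbut-2-ene, t-BuOH–H2O, 0 °C → rt
Reagents that add atoms: ozone, [O-][O+]=O; sodium chlorite, [Na+].[O-]Cl=O
Why: Ozonolysis of the terminal alkene gives the aldehyde, which is oxidised without purification by NaClO2 (Pinnick oxidation) under buffered conditions that should not epimerise the α-centre; the peroxide and the primary alcohol are untouched.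

Step 11
Reactants: 16 (2R)-2-[(3S,6S)-6-(hydroxymethyl)-6-methyl-1,2-dioxan-3-yl]propanoic acid
Product: 17 (2R)-2-[(3S,6S)-6-formyl-6-methyl-1,2-dioxan-3-yl]propanoic acid
Conditions: Dess–Martin periodinane, CH2Cl2, 0 °C → rt
Reagents that add atoms: none
Why: Dess–Martin oxidation of the primary alcohol under neutral conditions gives an aldehyde on the quaternary peroxide carbon, which can neither enolise nor eliminate.

Step 12
Reactants: 17 (2R)-2-[(3S,6S)-6-formyl-6-methyl-1,2-dioxan-3-yl]propanoic acid
Product: 18 (2R)-2-[(3S,6S)-6-ethenyl-6-methyl-1,2-dioxan-3-yl]propanoic acid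
Conditions: Ph3PCH3Br, KN(SiMe3)2, THF, 0 °C; then 17, −78 → 0 °C; aqueous NaH2PO4 work-up
Reagents that add atoms: methyltriphenylphosphonium bromide, C[P+](c1ccccc1)(c1ccccc1)c1ccccc1.[Br-]
Why: Wittig methylenation of the aldehyde; the first equivalent of ylide only deprotonates the acid, and the carboxylate protects the α-centre from enolisation and the β-peroxide from elimination.

Step 13
Reactants: 19 but-1-en-3-yne
Product: 21 (1E)-1-iodo-2-methylbuta-1,3-diene, via dimethyl[(1E)-2-methylbuta-1,3-dien-1-yl]alumane 20 (not isolated)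
Conditions: AlMe3, Cp2ZrCl2 (cat.), CH2Cl2, 0 °C → rt; then I2, THF, −30 → 0 °C
Reagents that add atoms: trimethylaluminium, C[Al](C)C; iodine, II
Why: Negishi zirconium-catalysed carboalumination adds methyl and aluminium syn across the alkyne with aluminium on the terminal carbon, and iodinolysis with retention gives the E-iodide.

Step 14
Reactants: 18 (2R)-2-[(3S,6S)-6-ethenyl-6-methyl-1,2-dioxan-3-yl]propanoic acid; 21 (1E)-1-iodo-2-methylbuta-1,3-diene
Product: 23 (2R)-2-[(3S,6R)-6-methyl-6-[(3E)-4-methylhexa-3,5-dien-1-yl]-1,2-dioxan-3-yl]propanoic acid, via alkyl-9-BBN borane 22 (not isolated)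
Conditions: 9-BBN (2.2 equiv), THF, 0 °C → rt; then 21, PdCl2(dppf), AsPh3, Cs2CO3, DMF–H2O, rt
Reagents that add atoms: none
Why: B-alkyl Suzuki–Miyaura coupling: 9-BBN (the first equivalent is taken up by the acid as an acyloxyborane that the aqueous base hydrolyses) puts boron on the terminal carbon of the vinyl group, and the alkylborane couples with the vinyl iodide with retention of the E geometry.

Step 15
Reactants: 23 (2R)-2-[(3S,6R)-6-methyl-6-[(3E)-4-methylhexa-3,5-dien-1-yl]-1,2-dioxan-3-yl]propanoic acid; 5 2,6,6-trimethylcyclohex-1-en-1-yl trifluoromethanesulfonate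
Product: 25 (2R)-2-[(3S,6R)-6-methyl-6-[(3E)-4-methyl-6-(2,6,6-trimethylcyclohex-1-en-1-yl)hex-3-en-1-yl]-1,2-dioxan-3-yl]propanoic acid, via alkyl-9-BBN borane 24 (not isolated)
Conditions: 9-BBN (2.2 equiv), THF, rt; then 5, PdCl2(dppf), AsPh3, Cs2CO3, DMF–H2O, 50 °C
Reagents that add atoms: none
Why: Second B-alkyl Suzuki–Miyaura coupling: 9-BBN hydroborates the monosubstituted end of the diene at its terminal carbon (the trisubstituted double bond reacts far more slowly), and the homoallylic borane couples with the enol triflate, which puts the tetrasubstituted ring alkene in place.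

Step 16
Reactants: 25 (2R)-2-[(3S,6R)-6-methyl-6-[(3E)-4-methyl-6-(2,6,6-trimethylcyclohex-1-en-1-yl)hex-3-en-1-yl]-1,2-dioxan-3-yl]propanoic acid
Product: 26 (2R)-2-[(3S,6R)-6-methyl-6-{2-[(2S,3S)-3-methyl-3-[2-(2,6,6-trimethylcyclohex-1-en-1-yl)ethyl]oxiran-2-yl]ethyl}-1,2-dioxan-3-yl]propanoic acid (CNP0204283.1)
Conditions: enantiomer of the D-fructose-derived Shi ketone (cat.), Oxone (2KHSO5·KHSO4·K2SO4), K2CO3, Bu4NHSO4, MeCN–CH2(OMe)2–aqueous Na2B4O7 buffer, 0 °C; then NaH2PO4 to pH 5
Reagents that add atoms: potassium peroxymonosulfate, [K+].[O-]S(=O)(=O)OO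
Why: Shi epoxidation: the chiral dioxirane formed from the ketone and KHSO5 transfers oxygen through a spiro transition state, and the enantiomer of the usual catalyst should deliver it to the face that gives the (S,S)-epoxide under catalyst control (the existing centres are remote); the unhindered trisubstituted alkene should react well before the tetrasubstituted ring alkene, which is shielded by the adjacent gem-dimethyl carbon.

Compound list
1 | 2-methylpentan-3-one | CCC(=O)C(C)C | starting material
2 | 1-chloro-3-iodopropane | ClCCCI | starting material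
3 | 6-chloro-2,4-dimethylhexan-3-one (racemic) | CC(C)C(=O)C(C)CCCCl | intermediate (not isolated)
4 | 2,2,6-trimethylcyclohexan-1-one (racemic) | CC1CCCC(C)(C)C1=O | intermediate
5 | 2,6,6-trimethylcyclohex-1-en-1-yl trifluoromethanesulfonate | CC1=C(OS(=O)(=O)C(F)(F)F)C(C)(C)CCC1 | intermediate
6 | (S)-2-methylglycidol, [(2S)-2-methyloxiran-2-yl]methanol | C1O[C@@]1(C)CO | starting material
7 | [(2R)-2-methyloxiran-2-yl]methyl 4-methylbenzenesulfonate | C1O[C@@]1(C)COS(=O)(=O)c1ccc(C)cc1 | intermediate
8 | (2R)-2-hydroxy-2-methylhept-6-en-1-yl 4-methylbenzenesulfonate (formed as its magnesium alkoxide) | C=CCC[C@@](C)(O)COS(=O)(=O)c1ccc(C)cc1 | intermediate (not isolated)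
9 | (2R)-2-(but-3-en-1-yl)-2-methyloxirane | C1O[C@]1(C)CCC=C | intermediate
10 | 3-[(2R)-2-methyloxiran-2-yl]propanal | C1O[C@]1(C)CCC=O | intermediate
11 | (3S,4R)-3-methyl-6-[(2R)-2-methyloxiran-2-yl]hex-1-en-4-ol | C1O[C@]1(C)CC[C@@H](O)[C@@H](C)C=C | intermediate
12 | (3S,4R)-3-methyl-6-[(2R)-2-methyloxiran-2-yl]hex-1-en-4-yl methanesulfonate | C1O[C@]1(C)CC[C@@H](OS(C)(=O)=O)[C@@H](C)C=C | intermediate
13 | (2S,5R,6S)-2-hydroperoxy-1-hydroxy-2,6-dimethyloct-7-en-5-yl methanesulfonate | OC[C@@](C)(OO)CC[C@@H](OS(C)(=O)=O)[C@@H](C)C=C | intermediate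
14 | [(3S,6S)-6-[(2S)-but-3-en-2-yl]-3-methyl-1,2-dioxan-3-yl]methanol | OC[C@]1(C)CC[C@@H]([C@@H](C)C=C)OO1 | intermediate
15 | (2R)-2-[(3S,6S)-6-(hydroxymethyl)-6-methyl-1,2-dioxan-3-yl]propanal | OC[C@]1(C)CC[C@@H]([C@@H](C)C=O)OO1 | intermediate (not isolated)
16 | (2R)-2-[(3S,6S)-6-(hydroxymethyl)-6-methyl-1,2-dioxan-3-yl]propanoic acid | OC[C@]1(C)CC[C@@H]([C@@H](C)C(=O)O)OO1 | intermediate
17 | (2R)-2-[(3S,6S)-6-formyl-6-methyl-1,2-dioxan-3-yl]propanoic acid | O=C[C@]1(C)CC[C@@H]([C@@H](C)C(=O)O)OO1 | intermediate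
18 | (2R)-2-[(3S,6S)-6-ethenyl-6-methyl-1,2-dioxan-3-yl]propanoic acid | C=C[C@]1(C)CC[C@@H]([C@@H](C)C(=O)O)OO1 | intermediate
19 | but-1-en-3-yne | C=CC#C | starting material
20 | dimethyl[(1E)-2-methylbuta-1,3-dien-1-yl]alumane | C=C/C(C)=C/[Al](C)C | intermediate (not isolated)
21 | (1E)-1-iodo-2-methylbuta-1,3-diene | C=C/C(C)=C/I | intermediate
22 | B-alkyl-9-BBN from 18 (boron on the terminal carbon of the former vinyl group; carboxyl group bound as the acyloxy-9-BBN) | C1CC2CCCC(C1)B2CC[C@]1(C)CC[C@@H]([C@@H](C)C(=O)OB2C3CCCC2CCC3)OO1 | intermediate (not isolated)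
23 | (2R)-2-[(3S,6R)-6-methyl-6-[(3E)-4-methylhexa-3,5-dien-1-yl]-1,2-dioxan-3-yl]propanoic acid | C=C/C(C)=C/CC[C@]1(C)CC[C@@H]([C@@H](C)C(=O)O)OO1 | intermediate
24 | B-alkyl-9-BBN from 23 (boron on the terminal carbon of the former diene; carboxyl group bound as the acyloxy-9-BBN) | C1CC2CCCC(C1)B2CC/C(C)=C/CC[C@]1(C)CC[C@@H]([C@@H](C)C(=O)OB2C3CCCC2CCC3)OO1 | intermediate (not isolated)
25 | (2R)-2-[(3S,6R)-6-methyl-6-[(3E)-4-methyl-6-(2,6,6-trimethylcyclohex-1-en-1-yl)hex-3-en-1-yl]-1,2-dioxan-3-yl]propanoic acid | CC1=C(CC/C(C)=C/CC[C@]2(C)CC[C@@H]([C@@H](C)C(=O)O)OO2)C(C)(C)CCC1 | intermediate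
26 | (2R)-2-[(3S,6R)-6-methyl-6-{2-[(2S,3S)-3-methyl-3-[2-(2,6,6-trimethylcyclohex-1-en-1-yl)ethyl]oxiran-2-yl]ethyl}-1,2-dioxan-3-yl]propanoic acid | CC1=C(CC[C@]2(C)O[C@H]2CC[C@]2(C)CC[C@@H]([C@@H](C)C(=O)O)OO2)C(C)(C)CCC1 | target

Total step count: 16 steps.
Longest linear sequence: 13 steps (steps 3–12 and 14–16, from 6 to 26).

The three steps most likely to fail

Step 1 (key step). The ring may fail to close on carbon: the second enolate can alkylate on oxygen, can form on the already alkylated side of the carbonyl, or can react between molecules. The fallback sets out from 1 and comes back at 4. Under KOtBu in THF, 1 adds to methyl acrylate at its isopropyl carbon (Michael addition) to give methyl 4,4-dimethyl-5-oxoheptanoate F1. This undergoes Claisen cyclisation in the same flask to 2,4,4-trimethylcyclohexane-1,3-dione F2; the same two ring bonds are formed, now funnelled by the stable diketonate. Oxalyl chloride with catalytic DMF converts the less hindered enol into 3-chloro-2,6,6-trimethylcyclohex-2-en-1-one F3. Hydrogenation over Pd on carbon with Et3N removes the chlorine and saturates the alkene to give 4.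

Step 8. Ionisation of the activated epoxide to a free tertiary cation would erode the configuration of the quaternary centre, and a hydride shift to an aldehyde or attack at the CH2 end could compete. The fallback sets out from 11 and comes back at 14; it reverses the order of the two C–O bond formations. Tf2O and 2,6-lutidine (CH2Cl2, −78 °C) convert 11 into (3S,4R)-3-methyl-6-[(2R)-2-methyloxiran-2-yl]hex-1-en-4-yl trifluoromethanesulfonate F4. The potassium salt of 2-methoxypropan-2-yl hydroperoxide (KOtBu, THF, 0 °C) displaces the triflate with inversion to give (2R)-2-[(3S,4S)-3-[(2-methoxypropan-2-yl)peroxy]-4-methylhex-5-en-1-yl]-2-methyloxirane F5. Camphorsulfonic acid in moist CH2Cl2 cleaves the ketal to (2R)-2-[(3S,4S)-3-hydroperoxy-4-methylhex-5-en-1-yl]-2-methyloxirane F6. Under the same acid, F6 opens the epoxide intramolecularly at its tertiary carbon (6-exo, inversion, in a tethered and therefore tighter transition state) to give 14.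

Step 15. Oxidative addition and transmetalation at the tetrasubstituted, doubly flanked enol triflate may be too slow at a temperature the peroxide tolerates, so that protodeboronation or palladium-induced cleavage of the O–O bond takes over. The fallback sets out from 5 and comes back at 25; it moves the hindered coupling to a robust small partner. (But-3-en-1-yn-1-yl)trimethylsilane is hydroborated with 9-BBN to 9-[4-(trimethylsilyl)but-3-yn-1-yl]-9-borabicyclo[3.3.1]nonane F7. F7 is coupled with 5 (PdCl2(dppf), K3PO4, DMF, 70 °C) to give trimethyl[4-(2,6,6-trimethylcyclohex-1-en-1-yl)but-1-yn-1-yl]silane F8. K2CO3 in MeOH gives 2-(but-3-yn-1-yl)-1,3,3-trimethylcyclohex-1-ene F9. AlMe3 with catalytic Cp2ZrCl2 gives dimethyl[(1E)-2-methyl-4-(2,6,6-trimethylcyclohex-1-en-1-yl)but-1-en-1-yl]alumane F10, and I2 converts it into 2-[(3E)-4-iodo-3-methylbut-3-en-1-yl]-1,3,3-trimethylcyclohex-1-ene F11. A room-temperature B-alkyl Suzuki coupling of F11 with borane 22 (PdCl2(dppf), AsPh3, Cs2CO3, DMF–H2O) then gives 25 directly, without 21, 23 and 24.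

Further compounds
F1 | step 1 | methyl 4,4-dimethyl-5-oxoheptanoate | CCC(=O)C(C)(C)CCC(=O)OC
F2 | step 1 | 2,4,4-trimethylcyclohexane-1,3-dione | CC1C(=O)CCC(C)(C)C1=O
F3 | step 1 | 3-chloro-2,6,6-trimethylcyclohex-2-en-1-one | CC1=C(Cl)CCC(C)(C)C1=O
F4 | step 8 | (3S,4R)-3-methyl-6-[(2R)-2-methyloxiran-2-yl]hex-1-en-4-yl trifluoromethanesulfonate | C1O[C@]1(C)CC[C@@H](OS(=O)(=O)C(F)(F)F)[C@@H](C)C=C
F5 | step 8 | (2R)-2-[(3S,4S)-3-[(2-methoxypropan-2-yl)peroxy]-4-methylhex-5-en-1-yl]-2-methyloxirane | C1O[C@]1(C)CC[C@@H]([C@@H](C)C=C)OOC(C)(C)OC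
F6 | step 8 | (2R)-2-[(3S,4S)-3-hydroperoxy-4-methylhex-5-en-1-yl]-2-methyloxirane | C1O[C@]1(C)CC[C@@H]([C@@H](C)C=C)OO
F7 | step 15 | 9-[4-(trimethylsilyl)but-3-yn-1-yl]-9-borabicyclo[3.3.1]nonane | C[Si](C)(C)C#CCCB1C2CCCC1CCC2
F8 | step 15 | trimethyl[4-(2,6,6-trimethylcyclohex-1-en-1-yl)but-1-yn-1-yl]silane | CC1=C(CCC#C[Si](C)(C)C)C(C)(C)CCC1
F9 | step 15 | 2-(but-3-yn-1-yl)-1,3,3-trimethylcyclohex-1-ene | CC1=C(CCC#C)C(C)(C)CCC1
F10 | step 15 | dimethyl[(1E)-2-methyl-4-(2,6,6-trimethylcyclohex-1-en-1-yl)but-1-en-1-yl]alumane | CC1=C(CC/C(C)=C/[Al](C)C)C(C)(C)CCC1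
F11 | step 15 | 2-[(3E)-4-iodo-3-methylbut-3-en-1-yl]-1,3,3-trimethylcyclohex-1-ene | CC1=C(CC/C(C)=C/I)C(C)(C)CCC1
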